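Every unit of reagent charged stays on the books: in the second phase, in the reaction phase, one per target, two per over-reacted product. How much of it stands in the reaction phase at any moment is what two chemists dispute here.

starting material 0.050 M; reagent in the second phase 1.20 equiv; protic impurity 2.50 mM; time 15 min; volume of the second phase over the first 0.50

- the target standing at 15 min, as a percentage of the starting material charged
- the change that raises the amount of target at 15 min, in percent of the starting material charged most ("none" if none brings more than 2 percentage points) (epsilon / beta / none)
- amount of target at 15 min, in percent of the starting material charged, after epsilon

- in the second phase: reagent in the second phase; everything else is in the first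
- charges count per volume of the first phase; a concentration in a rate is the amount of a species over the volume of its own phase; every rate counts per litre of the first phase
- run time (flask): 15 min

    reagent in the reaction phase ⇌ reagent in the second phase, rate k1*([reagent in the reaction phase] - [reagent in the second phase]/K1) per volume of the first phase (K1 = 47, k1 = 0.0087 s⁻¹)
    starting material + reagent in the reaction phase → target (k2 = 0.23 M⁻¹ s⁻¹)
    reagent in the reaction phase + target → over-reacted product (k3 = 0.72 M⁻¹ s⁻¹)
    starting material ⇌ dormant form (K4 = 0.45, k4 = 0.014 s⁻¹)
    starting material + protic impurity → quenched substrate (k5 = 1.3 M⁻¹ s⁻¹)

All amounts below are fractions of the starting material charged. Both chemists begin alike. The protic impurity takes 5.00 %, the dormant form takes its equilibrium share of the rest, and free starting material is left at 0.655. At a constant reagent level, target climbs towards free starting material times the ratio of the making constant to the over-reaction constant, 0.319, by the factor one minus exp(−over-reaction constant × level × time).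

The first chemist takes passage between the phases as instant, which puts the reagent at its partition level, 5.11 %, and gives 16.9 % target at 15 min.

I take the second view. Starting material consumes the reagent at a pseudo-first-order 0.452 min⁻¹, and the transfer coefficient of 0.52 min⁻¹ is only slightly faster. The level is therefore the partition level times the holding fraction, the transfer coefficient over itself plus the reagent's pseudo-first-order losses. That is 0.536, about half, and with free starting material and the second phase held constant I commit to 12.3 %. Doubling the charge doubles the partition level, whereas doubling the transfer coefficient lifts the holding fraction to 0.698, a factor of only 1.30. I choose epsilon.

The forecast says 9.6 % (8.8 % to 10.4 %), epsilon, and 12.9 % (11.8 % to 14 %), on the ground that “its slow leak sets a low, roughly steady level”. Its target is lower than mine.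

The simulation gives 9.69 %, epsilon with 3.3 percentage points against 1.5 points for beta, and 13.0 %.

The first chemist's ground is far faster passage: a thousand times as fast, this flask stands at 13.0 %. A charge of 0.429 equiv would take this flask's target outside the forecast's range. At 15.0 min this flask makes reagent in the reaction phase 0.973 times as fast as it uses it up, and its standing amounts give a holding fraction of 0.467. The neighbour charged at 0.013 M reckons at 0.815, hence a level of 3.82 %, and it reads 3.85 % with target at 4.53 %.

The numbers come from no measurement; the run is a simulation.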